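**Retrosynthetic overview**

1. The (Z)-alkene comes from cis-semihydrogenation of diaryl alkyne 24, made by Sonogashira coupling of terminal alkyne 21 with preformed 8-iodo-5,7-dimethoxycoumarin 23 (ring A).
2. The pyranone of coumarin ring B is annulated late onto phenol 17 (ortho-formylation, ketene-ylide Wittig lactonisation); the alkyne comes from lactol 15 by Ohira–Bestmann homologation.
3. Feature used: on the cyclohexene (C1 quaternary with CH3 and the styryl carbon; C2H2; C3H2; C4(CH3)=C5H; C6H bonded to C8 of ring B) the styryl carbon and the aryl group are cis, and O1 of ring B is ortho to the C6–aryl bond. Styryl carbon (as C=O), O1 and the aryl ring therefore map onto a cis-fused aryl δ-lactone, so C1–C6 is the former C3=C4 bond of a 3-formyl-5,7-dimethoxycoumarin and the formyl group is the future C1 methyl (C1–C6 = C6a, C7, C8, C9, C10, C10a of the benzo[c]chromenone).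
4. Key disconnection: C1–C2 and C5–C6 by [4+2] addition of (E)-1-silyl-2-methylbutadiene 9 to formylcoumarin 6; the silyl group is carried only to move the alkene from C3=C4 to C4=C5 by protodesilylation.
5. Ring order: pyranone of 6, then the cyclohexene (Diels–Alder), lactone opened, pyranone of ring B rebuilt on the freed phenol, ring A coumarin attached intact.

Key step: step 6

Assumption: the sense of facial induction of the bis(oxazoline) complex of divalent copper on this new dienophile cannot be assigned on paper; the (S,S)-ligand is written, and the (R,R)-ligand is to be used if the first adduct proves to be the (6aR,10aR) enantiomer.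

**Route**

Step 1
Reactants: 1 2-hydroxy-4,6-dimethoxybenzaldehyde; 2 Meldrum's acid (2,2-dimethyl-1,3-dioxane-4,6-dione)
Product: 4 5,7-dimethoxy-2-oxo-2H-chromene-3-carboxylic acid, via arylidene Meldrum's acid 3 (not isolated)
Conditions: piperidine (cat.), AcOH (cat.), EtOH, reflux
Reagents that add atoms: none
Why: Knoevenagel condensation with Meldrum's acid is followed in the same pot by attack of the phenol on the activated acyl carbon with loss of acetone, which closes the pyranone and leaves the 3-carboxylic acid directly.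

Step 2
Reactants: 4 5,7-dimethoxy-2-oxo-2H-chromene-3-carboxylic acid
Product: 5 5,7-dimethoxy-2-oxo-2H-chromene-3-carbonyl chloride
Conditions: SOCl2, DMF (cat.), toluene, 80 °C; evaporate
Reagents that add atoms: thionyl chloride, O=S(Cl)Cl
Why: Standard acid chloride formation under DMF catalysis; the lactone and aryl ethers are inert.

Step 3
Reactants: 5 5,7-dimethoxy-2-oxo-2H-chromene-3-carbonyl chloride
Product: 6 5,7-dimethoxy-2-oxo-2H-chromene-3-carbaldehyde
Conditions: LiAlH(Ot-Bu)3 (1.05 equiv), THF, −78 °C; aq. NH4Cl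
Reagents that add atoms: none
Why: Partial reduction of an acyl chloride, in which the bulky, weakly reducing alkoxyhydride transfers one hydride at −78 °C and should stop at the aldehyde without touching the lactone or the conjugated C3=C4 bond.

Step 4
Reactants: 7 3-methyl-2,5-dihydrothiophene 1,1-dioxide (3-methyl-3-sulfolene)
Product: 8 3-methyl-2-(trimethylsilyl)-2,5-dihydrothiophene 1,1-dioxide (racemic)
Conditions: Me3SiCl (1.5 equiv), then LiN(SiMe3)2 (1.05 equiv, added last), THF, −78 °C
Reagents that add atoms: chlorotrimethylsilane, C[Si](C)(C)Cl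
Why: C-silylation of an α-sulfonyl carbanion under in-situ quench: deprotonation at C2 gives the allyl-sulfonyl anion with the methyl on its central carbon (the C5 anion would carry it at a terminus), and the silyl chloride already present traps it before the ring can open.

Step 5
Reactants: 8 3-methyl-2-(trimethylsilyl)-2,5-dihydrothiophene 1,1-dioxide
Product: 9 (E)-trimethyl(2-methylbuta-1,3-dien-1-yl)silane
Conditions: neat, hydroquinone (trace), 135 °C, 150 mbar, diene distilled into a cold trap
Reagents that add atoms: none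
Why: Thermal cheletropic extrusion of SO2 from a 3-sulfolene is disrotatory with the C2 substituent turning outward, so the silyl group ends trans to the vinyl group and only the (E)-diene should form.

Step 6
Reactants: 6 5,7-dimethoxy-2-oxo-2H-chromene-3-carbaldehyde; 9 (E)-trimethyl(2-methylbuta-1,3-dien-1-yl)silane
Product: 10 cis-fused (6aS,10aS)-1,3-dimethoxy-9-methyl-6-oxo-10-(trimethylsilyl)-6a,7,10,10a-tetrahydro-6H-benzo[c]chromene-6a-carbaldehyde (C10 either epimer)
Conditions: Cu(OTf)2 (20 mol %), 2,2′-isopropylidenebis[(4S)-4-tert-butyl-2-oxazoline] (22 mol %), 4 Å MS, CH2Cl2, rt, 10 kbar; diene in threefold excess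
Reagents that add atoms: none
Why: Proposed new method: the bis(oxazoline) complex of divalent copper should bind the formyl and lactone carbonyl oxygens of 6 as a six-membered chelate and lower the LUMO of the push–pull C3=C4 bond, across which the s-cis diene adds in a concerted, asynchronous normal-demand [4+2] cycloaddition; the closest known reactions are Lewis-acid- or pressure-promoted Diels–Alder additions of simple 1,3-dienes to 3-acyl- and 3-alkoxycarbonylcoumarins and bis(oxazoline)–Cu-catalysed cycloadditions of chelating 1,3-dicarbonyl dienophiles. The cyclohexene closes by cycloaddition, the C6a–C7 and C10–C10a bonds forming suprafacially on both partners, so the new carbocycle is necessarily cis-fused to the lactone. At C6a and C10a the relative configuration follows from suprafacial addition to the ring-locked alkene (formyl cis to H-10a, hence trans to the aryl ring) and the absolute configuration from the C2-symmetric ligand, whose tert-butyl group screens one face of the chelated dienophile; C10 depends on endo or exo approach and needs no control because it is erased in step 7. Regiochemistry is required and is secured by the diene: the C2 methyl raises the HOMO coefficient at the silyl-bearing C1, and the charge developing at C2 is tertiary and beta to silicon, so C1 bonds to the electrophilic coumarin C4 and the CH2 terminus to C3. Periselectivity for C=C over the formyl C=O or the oxadiene is expected from two-point binding, and the (E)-geometry with silicon outside lets the diene reach the s-cis form. Both forming bonds are crowded (peri 5-methoxy, SiMe3) and the methoxy groups donate into C4, which is why the reaction is run under pressure.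

Step 7
Reactants: 10 silyl adduct
Product: 11 (6aS,10aS)-1,3-dimethoxy-9-methyl-6-oxo-6a,7,8,10a-tetrahydro-6H-benzo[c]chromene-6a-carbaldehyde
Conditions: CF3CO2H (5 equiv), CH2Cl2, 0 °C; aq. NaHCO3
Reagents that add atoms: none
Why: Protodesilylation of an allylsilane (SE2′): protonation at C8 gives the tertiary C9 cation beta to silicon, loss of the silyl group places the alkene at C9=C10 regiospecifically, and C6a and C10a are not touched.

Step 8
Reactants: 11 aldehyde
Product: 12 (6aS,10aS)-6a-(hydroxymethyl)-1,3-dimethoxy-9-methyl-6a,7,8,10a-tetrahydro-6H-benzo[c]chromen-6-one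
Conditions: NaBH4, THF–MeOH (4:1), −40 °C; AcOH quench
Reagents that add atoms: none
Why: Chemoselective borohydride reduction of the aldehyde at low temperature, where the hindered aryl lactone reacts far more slowly and the protic medium keeps the new alkoxide from attacking the lactone.

Step 9
Reactants: 12 alcohol
Product: 13 (6aR,10aS)-6a-(iodomethyl)-1,3-dimethoxy-9-methyl-6a,7,8,10a-tetrahydro-6H-benzo[c]chromen-6-one
Conditions: I2, PPh3, imidazole, toluene, 80 °C
Reagents that add atoms: iodine, II
Why: Appel-type iodination; the neopentyl position needs heating but cannot eliminate because the neighbouring carbon is quaternary (the descriptor at C6a changes by priority only).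

Step 10
Reactants: 13 iodide
Product: 14 (6aS,10aS)-1,3-dimethoxy-6a,9-dimethyl-6a,7,8,10a-tetrahydro-6H-benzo[c]chromen-6-one
Conditions: Bu3SnH (2 equiv, 0.3 M), AIBN (cat.), benzene, 80 °C
Reagents that add atoms: none
Why: Radical chain dehalogenation, in which the primary radical is quenched by the concentrated stannane faster than any 1,2-acyl shift and no bond to the quaternary centre is broken.

Step 11
Reactants: 14 methyl lactone
Product: 15 (6aS,10aS)-1,3-dimethoxy-6a,9-dimethyl-6a,7,8,10a-tetrahydro-6H-benzo[c]chromen-6-ol (C6 epimers)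
Conditions: i-Bu2AlH (1.2 equiv), CH2Cl2, −78 °C; aq. KNa tartrate
Reagents that add atoms: none
Why: Partial reduction of a lactone to the lactol, the tetrahedral aluminate being stable at −78 °C and the carbonyl next to the quaternary carbon resisting a second hydride transfer.

Step 12
Reactants: 15 lactol
Product: 17 2-[(1R,6S)-6-ethynyl-3,6-dimethylcyclohex-2-en-1-yl]-3,5-dimethoxyphenol, via open-chain hydroxy aldehyde 16 (not isolated)
Conditions: dimethyl (1-diazo-2-oxopropyl)phosphonate (2.5 equiv), K2CO3 (4 equiv), MeOH, 0 °C to rt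
Reagents that add atoms: dimethyl (1-diazo-2-oxopropyl)phosphonate, COP(=O)(OC)C(=[N+]=[N-])C(C)=O
Why: Ohira–Bestmann homologation of a lactol through its open form: the diazomethylphosphonate anion formed by methanolysis adds to the non-enolisable aldehyde, Horner–Wadsworth–Emmons-type elimination and loss of N2 give the alkylidene carbene, and 1,2-hydrogen shift gives the terminal alkyne with the phenol set free.

Step 13
Reactants: 17 alkynyl phenol
Product: 19 3-[(1R,6S)-6-ethynyl-3,6-dimethylcyclohex-2-en-1-yl]-2-hydroxy-4,6-dimethoxybenzaldehyde, via ortho-hydroxymethyl phenol 18 (not isolated)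
Conditions: MgCl2 (3 equiv), Et3N (6 equiv), (CH2O)n (8 equiv), MeCN, reflux; 1 M HCl
Reagents that add atoms: paraformaldehyde (formaldehyde), C=O
Why: Magnesium-mediated ortho-formylation of a phenol (Casnati–Skattebøl), in which the magnesium phenoxide delivers formaldehyde only to the free ortho carbon, not to the carbon between the two methoxy groups, and a second formaldehyde oxidises the benzylic alkoxide by hydride transfer.

Step 14
Reactants: 19 salicylaldehyde
Product: 21 8-[(1R,6S)-6-ethynyl-3,6-dimethylcyclohex-2-en-1-yl]-5,7-dimethoxy-2H-chromen-2-one, via aryl phosphoranylideneacetate 20 (not isolated)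
Conditions: Ph3P=C=C=O (1.3 equiv), toluene, 110 °C
Reagents that add atoms: (triphenylphosphoranylidene)ketene, O=C=C=P(c1ccccc1)(c1ccccc1)c1ccccc1
Why: Domino addition–intramolecular Wittig reaction: the phenol adds across the ketene ylide to give an ester-stabilised ylide, which olefinates the neighbouring aldehyde and so closes the pyranone of ring B.

Step 15
Reactants: 22 5,7-dimethoxy-2H-chromen-2-one
Product: 23 8-iodo-5,7-dimethoxy-2H-chromen-2-one
Conditions: N-iodosuccinimide (1.05 equiv), CF3CO2H (0.3 equiv), MeCN, 0 °C to rt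
Reagents that add atoms: N-iodosuccinimide, O=C1CCC(=O)N1I
Why: Electrophilic aromatic iodination, expected at C8 (ortho to the 7-methoxy group and the ring oxygen, para to the 5-methoxy group) in preference to C6 between the two methoxy groups; the site is to be confirmed by NOE before use.

Step 16
Reactants: 21 terminal alkyne; 23 8-iodo-5,7-dimethoxy-2H-chromen-2-one
Product: 24 8-[(1R,6S)-6-[(5,7-dimethoxy-2-oxo-2H-chromen-8-yl)ethynyl]-3,6-dimethylcyclohex-2-en-1-yl]-5,7-dimethoxy-2H-chromen-2-one
Conditions: Pd(PPh3)2Cl2 (5 mol %), CuI (10 mol %), Et3N, DMF, 50 °C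
Reagents that add atoms: none
Why: Sonogashira coupling of a terminal alkyne with an aryl iodide; both lactones tolerate the amine base at this temperature.

Step 17
Reactants: 24 diaryl alkyne
Product: 25 8-[(1R,6R)-6-[(Z)-2-(5,7-dimethoxy-2-oxo-2H-chromen-8-yl)ethenyl]-3,6-dimethylcyclohex-2-en-1-yl]-5,7-dimethoxy-2H-chromen-2-one (CNP0164660.3)
Conditions: H2 (1 atm), Lindlar catalyst (Pd/CaCO3 poisoned with Pb(OAc)2), quinoline, EtOAc, rt; stopped after 1 equiv H2
Reagents that add atoms: none
Why: Lindlar semihydrogenation delivers both hydrogens to one face of the alkyne to give the (Z)-alkene, while the trisubstituted ring alkene and the conjugated coumarin C3=C4 bonds should not be reduced on the poisoned catalyst.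

**Compound list**

1 | 2-hydroxy-4,6-dimethoxybenzaldehyde | COc1cc(O)c(C=O)c(OC)c1 | starting material
2 | Meldrum's acid (2,2-dimethyl-1,3-dioxane-4,6-dione) | CC1(C)OC(=O)CC(=O)O1 | starting material
3 | 5-(2-hydroxy-4,6-dimethoxybenzylidene)-2,2-dimethyl-1,3-dioxane-4,6-dione | COc1cc(O)c(C=C2C(=O)OC(C)(C)OC2=O)c(OC)c1 | intermediate (not isolated)
4 | 5,7-dimethoxy-2-oxo-2H-chromene-3-carboxylic acid | COc1cc(OC)c2cc(C(=O)O)c(=O)oc2c1 | intermediate
5 | 5,7-dimethoxy-2-oxo-2H-chromene-3-carbonyl chloride | COc1cc(OC)c2cc(C(=O)Cl)c(=O)oc2c1 | intermediate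
6 | 5,7-dimethoxy-2-oxo-2H-chromene-3-carbaldehyde | COc1cc(OC)c2cc(C=O)c(=O)oc2c1 | intermediate
7 | 3-methyl-2,5-dihydrothiophene 1,1-dioxide | CC1=CCS(=O)(=O)C1 | starting material
8 | 3-methyl-2-(trimethylsilyl)-2,5-dihydrothiophene 1,1-dioxide (racemic) | CC1=CCS(=O)(=O)C1[Si](C)(C)C | intermediate
9 | (E)-trimethyl(2-methylbuta-1,3-dien-1-yl)silane | C=C/C(C)=C/[Si](C)(C)C | intermediate
10 | (6aS,10aS)-1,3-dimethoxy-9-methyl-6-oxo-10-(trimethylsilyl)-6a,7,10,10a-tetrahydro-6H-benzo[c]chromene-6a-carbaldehyde (C10 either epimer) | O=C[C@]12CC=C(C)C([Si](C)(C)C)[C@H]1c1c(OC)cc(OC)cc1OC2=O | intermediate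
11 | (6aS,10aS)-1,3-dimethoxy-9-methyl-6-oxo-6a,7,8,10a-tetrahydro-6H-benzo[c]chromene-6a-carbaldehyde | O=C[C@]12CCC(C)=C[C@H]1c1c(OC)cc(OC)cc1OC2=O | intermediate
12 | (6aS,10aS)-6a-(hydroxymethyl)-1,3-dimethoxy-9-methyl-6a,7,8,10a-tetrahydro-6H-benzo[c]chromen-6-one | OC[C@]12CCC(C)=C[C@H]1c1c(OC)cc(OC)cc1OC2=O | intermediate
13 | (6aR,10aS)-6a-(iodomethyl)-1,3-dimethoxy-9-methyl-6a,7,8,10a-tetrahydro-6H-benzo[c]chromen-6-one | IC[C@]12CCC(C)=C[C@H]1c1c(OC)cc(OC)cc1OC2=O | intermediate
14 | (6aS,10aS)-1,3-dimethoxy-6a,9-dimethyl-6a,7,8,10a-tetrahydro-6H-benzo[c]chromen-6-one | C[C@]12CCC(C)=C[C@H]1c1c(OC)cc(OC)cc1OC2=O | intermediate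
15 | (6aS,10aS)-1,3-dimethoxy-6a,9-dimethyl-6a,7,8,10a-tetrahydro-6H-benzo[c]chromen-6-ol (C6 epimers) | C[C@]12CCC(C)=C[C@H]1c1c(OC)cc(OC)cc1OC2O | intermediate
16 | (1S,2S)-2-(2-hydroxy-4,6-dimethoxyphenyl)-1,4-dimethylcyclohex-3-ene-1-carbaldehyde | O=C[C@@]1(C)CCC(C)=C[C@H]1c1c(OC)cc(OC)cc1O | intermediate (not isolated)
17 | 2-[(1R,6S)-6-ethynyl-3,6-dimethylcyclohex-2-en-1-yl]-3,5-dimethoxyphenol | C#C[C@@]1(C)CCC(C)=C[C@H]1c1c(OC)cc(OC)cc1O | intermediate
18 | 2-[(1R,6S)-6-ethynyl-3,6-dimethylcyclohex-2-en-1-yl]-6-(hydroxymethyl)-3,5-dimethoxyphenol | C#C[C@@]1(C)CCC(C)=C[C@H]1c1c(OC)cc(OC)c(CO)c1O | intermediate (not isolated)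
19 | 3-[(1R,6S)-6-ethynyl-3,6-dimethylcyclohex-2-en-1-yl]-2-hydroxy-4,6-dimethoxybenzaldehyde | C#C[C@@]1(C)CCC(C)=C[C@H]1c1c(OC)cc(OC)c(C=O)c1O | intermediate
20 | 2-[(1R,6S)-6-ethynyl-3,6-dimethylcyclohex-2-en-1-yl]-6-formyl-3,5-dimethoxyphenyl (triphenylphosphoranylidene)acetate | C#C[C@@]1(C)CCC(C)=C[C@H]1c1c(OC)cc(OC)c(C=O)c1OC(=O)C=P(c1ccccc1)(c1ccccc1)c1ccccc1 | intermediate (not isolated)
21 | 8-[(1R,6S)-6-ethynyl-3,6-dimethylcyclohex-2-en-1-yl]-5,7-dimethoxy-2H-chromen-2-one | C#C[C@@]1(C)CCC(C)=C[C@H]1c1c(OC)cc(OC)c2ccc(=O)oc12 | intermediate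
22 | 5,7-dimethoxy-2H-chromen-2-one | COc1cc(OC)c2ccc(=O)oc2c1 | starting material
23 | 8-iodo-5,7-dimethoxy-2H-chromen-2-one | COc1cc(OC)c2ccc(=O)oc2c1I | intermediate
24 | 8-[(1R,6S)-6-[(5,7-dimethoxy-2-oxo-2H-chromen-8-yl)ethynyl]-3,6-dimethylcyclohex-2-en-1-yl]-5,7-dimethoxy-2H-chromen-2-one | COc1cc(OC)c2ccc(=O)oc2c1C#C[C@@]1(C)CCC(C)=C[C@H]1c1c(OC)cc(OC)c2ccc(=O)oc12 | intermediate
25 | 8-[(1R,6R)-6-[(Z)-2-(5,7-dimethoxy-2-oxo-2H-chromen-8-yl)ethenyl]-3,6-dimethylcyclohex-2-en-1-yl]-5,7-dimethoxy-2H-chromen-2-one | COc1cc(OC)c2ccc(=O)oc2c1/C=C\[C@@]1(C)CCC(C)=C[C@H]1c1c(OC)cc(OC)c2ccc(=O)oc12 | target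

**Step count**

Total: 17 steps. Longest linear sequence: 14 steps (1, 2, 3, 6–14, 16, 17, from compound 1).

**Steps most likely to fail**

1. Step 6 (proposed new method). The dienophile may be too unreactive, because both methoxy groups donate into C4 and both forming bonds are crowded. Attack may also turn stepwise and end in desilylative conjugate dienylation or addition at the formyl group instead of ring closure, or the face selection may be poor. Fallback with known chemistry, setting out from 5 and returning at 12: acid chloride 5 is esterified (t-BuOH, pyridine, DMAP, CH2Cl2) to tert-butyl 5,7-dimethoxy-2-oxo-2H-chromene-3-carboxylate F1. F1 and diene 9 are combined without a chiral catalyst under the conditions known for 3-alkoxycarbonylcoumarins (CH2Cl2, 10–12 kbar, 40 °C, ZnCl2 if needed) to give the racemic cis-fused tert-butyl 1,3-dimethoxy-9-methyl-6-oxo-10-(trimethylsilyl)-6a,7,10,10a-tetrahydro-6H-benzo[c]chromene-6a-carboxylate F2. CF3CO2H in CH2Cl2 then effects protodesilylation and tert-butyl ester cleavage in one operation to give racemic 1,3-dimethoxy-9-methyl-6-oxo-6a,7,8,10a-tetrahydro-6H-benzo[c]chromene-6a-carboxylic acid F3. Classical resolution by crystallisation with 1-phenylethylamine (whichever enantiomer gives the wanted salt as the less soluble one) gives 1-phenylethylammonium (6aS,10aS)-1,3-dimethoxy-9-methyl-6-oxo-6a,7,8,10a-tetrahydro-6H-benzo[c]chromene-6a-carboxylate F4. The (6aS,10aS)-acid set free from this salt with 1 M HCl, which is the enantiomer of F3 that is drawn, is reduced through its mixed anhydride (i-BuOCOCl, N-methylmorpholine, THF, −15 °C; NaBH4, H2O) to alcohol 12, and the route continues at step 9.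

2. Step 12. Homologation may stall because the lactol opens reluctantly and the neopentyl carbonyl of the phenoxide-bearing open form is hindered, so the diazophosphonate anion decomposes before it adds. Fallback from 15, returning at 17: Wittig chloromethylenation with Ph3P=CHCl (from (chloromethyl)triphenylphosphonium chloride and KOt-Bu, excess, THF, 0 °C to rt) gives 2-[(1R,6S)-6-(2-chloroethenyl)-3,6-dimethylcyclohex-2-en-1-yl]-3,5-dimethoxyphenol F5 as an E/Z mixture. Dehydrochlorination with n-BuLi (3.5 equiv, THF, −78 to 0 °C) and protonation then give alkyne 17.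

3. Step 17. Hydrogenation of the doubly hindered alkyne may be slow, and forcing it may lead to over-reduction of the new alkene or of a coumarin C3=C4 bond. Fallback from 21, returning at 25, in which the (Z)-geometry is fixed before the carbon–carbon bond is made: alkyne 21 is iodinated (N-iodosuccinimide, AgNO3 cat., acetone) to 8-[(1R,6S)-6-(iodoethynyl)-3,6-dimethylcyclohex-2-en-1-yl]-5,7-dimethoxy-2H-chromen-2-one F6. Diimide reduction (2-nitrobenzenesulfonylhydrazide, Et3N, THF–i-PrOH, rt) gives 8-[(1R,6S)-6-[(Z)-2-iodoethenyl]-3,6-dimethylcyclohex-2-en-1-yl]-5,7-dimethoxy-2H-chromen-2-one F7. Iodide 23 is converted by Miyaura borylation (bis(pinacolato)diboron, Pd(dppf)Cl2, KOAc, dioxane, 80 °C) into 5,7-dimethoxy-8-(4,4,5,5-tetramethyl-1,3,2-dioxaborolan-2-yl)-2H-chromen-2-one F8. Suzuki–Miyaura coupling of F7 with F8 (Pd(OAc)2, SPhos, K3PO4, toluene–H2O, 60 °C) proceeds with retention of alkene geometry and gives 25.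

**Further compounds**

F1 | step 6 | tert-butyl 5,7-dimethoxy-2-oxo-2H-chromene-3-carboxylate | COc1cc(OC)c2cc(C(=O)OC(C)(C)C)c(=O)oc2c1
F2 | step 6 | racemic cis-fused tert-butyl 1,3-dimethoxy-9-methyl-6-oxo-10-(trimethylsilyl)-6a,7,10,10a-tetrahydro-6H-benzo[c]chromene-6a-carboxylate (one enantiomer drawn) | CC(C)(C)OC(=O)[C@]12CC=C(C)C([Si](C)(C)C)[C@H]1c1c(OC)cc(OC)cc1OC2=O
F3 | step 6 | racemic cis-fused 1,3-dimethoxy-9-methyl-6-oxo-6a,7,8,10a-tetrahydro-6H-benzo[c]chromene-6a-carboxylic acid (one enantiomer drawn) | OC(=O)[C@]12CCC(C)=C[C@H]1c1c(OC)cc(OC)cc1OC2=O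
F4 | step 6 | 1-phenylethylammonium (6aS,10aS)-1,3-dimethoxy-9-methyl-6-oxo-6a,7,8,10a-tetrahydro-6H-benzo[c]chromene-6a-carboxylate (one enantiomer of the amine, drawn without its configuration) | CC([NH3+])c1ccccc1.[O-]C(=O)[C@]12CCC(C)=C[C@H]1c1c(OC)cc(OC)cc1OC2=O
F5 | step 12 | 2-[(1R,6S)-6-(2-chloroethenyl)-3,6-dimethylcyclohex-2-en-1-yl]-3,5-dimethoxyphenol (E/Z mixture) | ClC=C[C@@]1(C)CCC(C)=C[C@H]1c1c(OC)cc(OC)cc1O
F6 | step 17 | 8-[(1R,6S)-6-(iodoethynyl)-3,6-dimethylcyclohex-2-en-1-yl]-5,7-dimethoxy-2H-chromen-2-one | IC#C[C@@]1(C)CCC(C)=C[C@H]1c1c(OC)cc(OC)c2ccc(=O)oc12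
F7 | step 17 | 8-[(1R,6S)-6-[(Z)-2-iodoethenyl]-3,6-dimethylcyclohex-2-en-1-yl]-5,7-dimethoxy-2H-chromen-2-one | I/C=C\[C@@]1(C)CCC(C)=C[C@H]1c1c(OC)cc(OC)c2ccc(=O)oc12
F8 | step 17 | 5,7-dimethoxy-8-(4,4,5,5-tetramethyl-1,3,2-dioxaborolan-2-yl)-2H-chromen-2-one | COc1cc(OC)c2ccc(=O)oc2c1B1OC(C)(C)C(C)(C)O1
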